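**Plan**
- Retrosynthetic cuts: (i) the benzyl–benzyl C–C bond between the 3-methoxybenzyl CH2 (ring A side) and the benzylic CH2 on ring B (the 4-hydroxy-3-aryloxyphenyl ring); (ii) the diaryl ether C–O bond between rings B and C; (iii) the bond from the hydroquinone ring D to its CH2.
- Enabling feature: the ring B hydroxyl is para to the ring B benzylic carbon, so ring B can be unmasked as a para-quinone methide (4-methylenecyclohexa-2,5-dienone). Its exocyclic CH2 accepts a 3-methoxybenzyl nucleophile with rearomatisation, so the C–C bond and the free ring B phenol arise together.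
- Forward: ring D is made from 1,4-benzoquinone by decarboxylative radical alkylation with 3-(4-bromophenyl)propanoic acid (C–D bibenzyl), then reduced and benzylated. An Ullmann etherification with 4-(benzyloxy)-3-hydroxybenzaldehyde adds ring B. Debenzylation, reduction and acetyl chloride give a triacetate benzylic chloride.
- Last step: excess 3-methoxybenzylmagnesium chloride strips the three acetates, triggers the quinone methide and adds to it, giving the target without a separate deprotection.
- Stereochemistry: none to set. The target has no stereocentre or other stereogenic element, so it is achiral and "single enantiomer" is met by the compound as drawn.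

Key step: step 7

**Step 1**
Reactants: 1 3-(4-bromophenyl)propanoic acid; 2 1,4-benzoquinone
Product: 3 2-[2-(4-bromophenyl)ethyl]cyclohexa-2,5-diene-1,4-dione
Conditions: AgNO3 (20 mol%), (NH4)2S2O8 (1.5 equiv), 2 (3 equiv), MeCN/H2O 1:1, 65 °C
Reagents that add atoms: none
Why: Silver/persulfate oxidative decarboxylation (Jacobsen–Torssell quinone alkylation) should turn the acid into a primary 2-arylethyl radical that adds to the excess quinone and is re-oxidised to the monoalkyl quinone, the aryl bromide being inert.

**Step 2**
Reactants: 3 2-[2-(4-bromophenyl)ethyl]cyclohexa-2,5-diene-1,4-dione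
Product: 5 1,4-bis(benzyloxy)-2-[2-(4-bromophenyl)ethyl]benzene, via hydroquinone 4 (not isolated)
Conditions: Na2S2O4, EtOAc/H2O, rt; crude 4 then BnBr (2.5 equiv), K2CO3, DMF, 60 °C, Ar
Reagents that add atoms: benzyl bromide, BrCc1ccccc1
Why: Dithionite reduction of the quinone followed by Williamson etherification of both phenols is a standard reductive alkylation and should mask ring D for the copper step.

**Step 3**
Reactants: 5 1,4-bis(benzyloxy)-2-[2-(4-bromophenyl)ethyl]benzene; 6 4-(benzyloxy)-3-hydroxybenzaldehyde
Product: 7 4-(benzyloxy)-3-{4-[2-(2,5-bis(benzyloxy)phenyl)ethyl]phenoxy}benzaldehyde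
Conditions: CuI (10 mol%), N,N-dimethylglycine·HCl (30 mol%), Cs2CO3 (2 equiv), 1,4-dioxane, 100 °C, Ar
Reagents that add atoms: none
Why: Ligand-accelerated Ullmann diaryl ether synthesis should couple the guaiacol-type phenoxide with the electron-neutral aryl bromide, as is usual for isovanillin-type phenols, with the non-enolisable aldehyde and the benzyl ethers untouched.

**Step 4**
Reactants: 7 4-(benzyloxy)-3-{4-[2-(2,5-bis(benzyloxy)phenyl)ethyl]phenoxy}benzaldehyde
Product: 8 3-{4-[2-(2,5-dihydroxyphenyl)ethyl]phenoxy}-4-hydroxybenzaldehyde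
Conditions: BCl3 (1 M in CH2Cl2, 6 equiv), pentamethylbenzene (9 equiv), CH2Cl2, −78 °C; MeOH/H2O quench
Reagents that add atoms: none
Why: Lewis-acid debenzylation of aryl benzyl ethers with pentamethylbenzene as cation scavenger should free all three phenols without reducing the aldehyde or C-benzylating the electron-rich rings.

**Step 5**
Reactants: 8 3-{4-[2-(2,5-dihydroxyphenyl)ethyl]phenoxy}-4-hydroxybenzaldehyde
Product: 9 2-(2-{4-[2-hydroxy-5-(hydroxymethyl)phenoxy]phenyl}ethyl)benzene-1,4-diol
Conditions: NaBH4 (excess), MeOH, 0 °C, Ar; aq NH4Cl to pH 6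
Reagents that add atoms: none
Why: Borohydride reduction of a 4-hydroxybenzaldehyde to the 4-hydroxybenzyl alcohol (the vanillin to vanillyl alcohol type) should proceed cleanly, and the near-neutral work-up avoids acid-induced self-condensation.

**Step 6**
Reactants: 9 2-(2-{4-[2-hydroxy-5-(hydroxymethyl)phenoxy]phenyl}ethyl)benzene-1,4-diol
Product: 10 2-(2-{4-[2-acetoxy-5-(chloromethyl)phenoxy]phenyl}ethyl)-1,4-phenylene diacetate
Conditions: AcCl (neat, large excess), 0 °C to rt; evaporate
Reagents that add atoms: acetyl chloride, CC(=O)Cl
Why: Acetyl chloride should O-acetylate the three phenols while the liberated HCl converts the para-oxygenated benzylic alcohol into the chloride (the known conversion of hydroxybenzyl alcohols into acetoxybenzyl chlorides), giving a storable latent quinone methide.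

**Step 7**
Reactants: 10 2-(2-{4-[2-acetoxy-5-(chloromethyl)phenoxy]phenyl}ethyl)-1,4-phenylene diacetate; 11 3-methoxybenzylmagnesium chloride (commercial THF solution)
Product: 14 2-(2-{4-[2-hydroxy-5-(2-(3-methoxyphenyl)ethyl)phenoxy]phenyl}ethyl)benzene-1,4-diol (the target), via chloromagnesium triphenoxide 12 (not isolated), via para-quinone methide 13 (not isolated)
Conditions: 11 (10 equiv, THF), slow addition of 10 in THF, −78 to 0 °C, Ar; degassed aq NH4Cl/1 M HCl
Reagents that add atoms: none
Why: Proposed new method: the Grignard reagent first cleaves the three aryl acetates (two equivalents per ester, the acetyl groups ending as a tertiary carbinol), and the ring B phenoxide so released, para to the chloromethyl carbon, expels chloride by 1,6-elimination to give the 2-aryloxy-4-methylenecyclohexa-2,5-dienone 13, whose exocyclic CH2 takes up a further equivalent of the benzyl Grignard in a 1,6-conjugate addition driven by rearomatisation of ring B. The closest known reaction types are the anionic generation of ortho-quinone methides from O-acylated salicyl derivatives with organomagnesium reagents and their capture by a second Grignard equivalent, the 1,6-addition of Grignard reagents to isolable 2,6-di-tert-butyl para-quinone methides, and the cyanide substitution of 4-hydroxybenzyl alcohols through the para-quinone methide; what lacks precedent is an unhindered, δ-unsubstituted para-quinone methide released by ester cleavage and intercepted by a benzylic Grignard reagent in the same flask. No ring is closed and no stereocentre is formed. The step needs C-attack at the exocyclic carbon in preference to 1,2-addition at the dienone carbonyl and to attack by magnesium phenoxides (oligomerisation): the methylene terminus is the least hindered site and the only one whose attack restores the aromatic sextet, and slow inverse addition of 10 into a large excess of 11 at low temperature keeps the quinone methide concentration minimal. Direct SN2 displacement of the benzylic chloride by 11 forms the same bond, so both pathways converge on 14, and the ring D phenoxides carry no leaving group and are simply protonated on acidic work-up.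

**Compound list**
1 | 3-(4-bromophenyl)propanoic acid | OC(=O)CCc1ccc(Br)cc1 | starting material
2 | 1,4-benzoquinone | O=C1C=CC(=O)C=C1 | starting material
3 | 2-[2-(4-bromophenyl)ethyl]cyclohexa-2,5-diene-1,4-dione | O=C1C=CC(=O)C(CCc2ccc(Br)cc2)=C1 | intermediate
4 | 2-[2-(4-bromophenyl)ethyl]benzene-1,4-diol | Oc1ccc(O)c(CCc2ccc(Br)cc2)c1 | intermediate
5 | 1,4-bis(benzyloxy)-2-[2-(4-bromophenyl)ethyl]benzene | Brc1ccc(CCc2cc(OCc3ccccc3)ccc2OCc2ccccc2)cc1 | intermediate
6 | 4-(benzyloxy)-3-hydroxybenzaldehyde | O=Cc1ccc(OCc2ccccc2)c(O)c1 | starting material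
7 | 4-(benzyloxy)-3-{4-[2-(2,5-bis(benzyloxy)phenyl)ethyl]phenoxy}benzaldehyde | O=Cc1ccc(OCc2ccccc2)c(Oc2ccc(CCc3cc(OCc4ccccc4)ccc3OCc3ccccc3)cc2)c1 | intermediate
8 | 3-{4-[2-(2,5-dihydroxyphenyl)ethyl]phenoxy}-4-hydroxybenzaldehyde | O=Cc1ccc(O)c(Oc2ccc(CCc3cc(O)ccc3O)cc2)c1 | intermediate
9 | 2-(2-{4-[2-hydroxy-5-(hydroxymethyl)phenoxy]phenyl}ethyl)benzene-1,4-diol | OCc1ccc(O)c(Oc2ccc(CCc3cc(O)ccc3O)cc2)c1 | intermediate
10 | 2-(2-{4-[2-acetoxy-5-(chloromethyl)phenoxy]phenyl}ethyl)-1,4-phenylene diacetate | CC(=O)Oc1ccc(CCl)cc1Oc1ccc(CCc2cc(OC(C)=O)ccc2OC(C)=O)cc1 | intermediate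
11 | 3-methoxybenzylmagnesium chloride | COc1cccc(C[Mg]Cl)c1 | starting material
12 | tris(chloromagnesium) phenoxide of 2-(2-{4-[5-(chloromethyl)-2-hydroxyphenoxy]phenyl}ethyl)benzene-1,4-diol | ClCc1ccc(O[Mg]Cl)c(Oc2ccc(CCc3cc(O[Mg]Cl)ccc3O[Mg]Cl)cc2)c1 | intermediate
13 | 2-{4-[2-(2,5-dihydroxyphenyl)ethyl]phenoxy}-4-methylenecyclohexa-2,5-dien-1-one, ring D as bis(chloromagnesium) phenoxide | C=C1C=CC(=O)C(Oc2ccc(CCc3cc(O[Mg]Cl)ccc3O[Mg]Cl)cc2)=C1 | intermediate
14 | 2-(2-{4-[2-hydroxy-5-(2-(3-methoxyphenyl)ethyl)phenoxy]phenyl}ethyl)benzene-1,4-diol (CNP0211397.0) | COc1cccc(CCc2ccc(O)c(Oc3ccc(CCc4cc(O)ccc4O)cc3)c2)c1 | target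

**Step count**
Total steps: 7. Longest linear sequence: 7 steps (1 to 14).

**Steps most likely to fail**

Step 7 (proposed new method). What may go wrong: the quinone methide may be captured by magnesium phenoxides faster than by the Grignard reagent, giving benzyl aryl ether or C-benzylated oligomers. Halogen–magnesium exchange at the benzylic chloride may also lead to Wurtz-type homodimers. The fallback uses known chemistry and sets out from 7. Wittig olefination of 7 with commercial (3-methoxybenzyl)triphenylphosphonium chloride and KOtBu in THF should give the stilbene 4-(benzyloxy)-3-{4-[2-(2,5-bis(benzyloxy)phenyl)ethyl]phenoxy}-1-[2-(3-methoxyphenyl)ethenyl]benzene F1 as an E/Z mixture. Hydrogenation of both isomers over Pd/C (H2, EtOAc/MeOH) should saturate the alkene and cleave the three benzyl ethers in one operation, so the fallback comes back to the route at 14.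

Step 6. What may go wrong: before the hydroquinone oxygens are acetylated, the ionising para-hydroxybenzyl centre may alkylate the electron-rich rings of a second molecule (Friedel–Crafts self-condensation), or acetylation may stop short in the acidic medium. The fallback sets out from 8 and separates the operations. Ac2O/pyridine with catalytic DMAP should give the triacetate aldehyde 2-{2-[4-(2-acetoxy-5-formylphenoxy)phenyl]ethyl}-1,4-phenylene diacetate F2. Chemoselective reduction of the aldehyde with BH3·SMe2 in THF at 0 °C should give the benzylic alcohol 2-(2-{4-[2-acetoxy-5-(hydroxymethyl)phenoxy]phenyl}ethyl)-1,4-phenylene diacetate F3. SOCl2 with catalytic DMF in CH2Cl2 at 0 °C should then convert F3 into the chloride, coming back to the route at 10.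

Step 3. What may go wrong: the hindered, aldehyde-bearing phenoxide may exchange slowly at copper, so that protodebromination of the aryl bromide and base-induced degradation of the aldehyde at 100 °C outrun ether formation. The fallback sets out from 5 and reverses the activation. Bromine–lithium exchange (n-BuLi, THF, −78 °C), B(OiPr)3 and aqueous acid should give {4-[2-(2,5-bis(benzyloxy)phenyl)ethyl]phenyl}boronic acid F4. Chan–Lam coupling of F4 with 6 (Cu(OAc)2, pyridine, 4 Å MS, CH2Cl2, air, rt) should form the diaryl ether at room temperature, coming back to the route at 7.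

**Further compounds**
F1 | step 7 | 4-(benzyloxy)-3-{4-[2-(2,5-bis(benzyloxy)phenyl)ethyl]phenoxy}-1-[2-(3-methoxyphenyl)ethenyl]benzene (E/Z mixture) | COc1cccc(C=Cc2ccc(OCc3ccccc3)c(Oc3ccc(CCc4cc(OCc5ccccc5)ccc4OCc4ccccc4)cc3)c2)c1
F2 | step 6 | 2-{2-[4-(2-acetoxy-5-formylphenoxy)phenyl]ethyl}-1,4-phenylene diacetate | CC(=O)Oc1ccc(C=O)cc1Oc1ccc(CCc2cc(OC(C)=O)ccc2OC(C)=O)cc1
F3 | step 6 | 2-(2-{4-[2-acetoxy-5-(hydroxymethyl)phenoxy]phenyl}ethyl)-1,4-phenylene diacetate | CC(=O)Oc1ccc(CO)cc1Oc1ccc(CCc2cc(OC(C)=O)ccc2OC(C)=O)cc1
F4 | step 3 | {4-[2-(2,5-bis(benzyloxy)phenyl)ethyl]phenyl}boronic acid | OB(O)c1ccc(CCc2cc(OCc3ccccc3)ccc2OCc2ccccc2)cc1
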